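**Retrosynthetic overview**
- Last bond made: the C(sp3)–C(sp3) bond between the allylic CH(CH3) carbon and the CH2CH2 tether. A nickel-catalysed stereoconvergent Negishi coupling (allyl radical from a racemic allylic chloride) joins the C19 chain fragment to the C12 ring fragment and sets the allylic methyl stereocentre.
- Chain fragment: the vinyl-bearing quaternary carbon comes from NHC–copper SN2' substitution of (E,E)-farnesyl phosphate with an alkenylalane. Farnesol is built from 5-bromo-2-methylpent-2-ene by two zirconium-catalysed methylaluminations and one sp3–sp2 Negishi coupling.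
- Ring fragment: the only ring (the cyclohexane) is closed first, in step 1, by an organocatalytic Michael/aldol annulation. Two methyl cuprate additions, a trans-selective enolate alkylation and a methylenation follow.

Assumption: the catalyst antipodes named in steps 1 and 16 are those expected from the usual facial models to give the drawn configurations; if a model run shows the opposite sense, the mirror-image catalyst is used.

**Route**

Step 1
Reactants: 1 propanal; 2 but-3-en-2-one
Product: 4 (4S)-4-methylcyclohex-2-en-1-one, via keto aldehyde 3 (not isolated)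
Conditions: (R)-α,α-diphenylprolinol trimethylsilyl ether (5 mol%), ethyl 3,4-dihydroxybenzoate (20 mol%), neat, 4 °C; then LiOH, i-PrOH, rt
Reagents that add atoms: none
Why: Enamine-mediated asymmetric Michael addition of propanal to the enone, in which the (R)-catalyst shields one enamine face and fixes the methyl-bearing carbon as S, is followed by an intramolecular aldol condensation (Robinson-type annulation) that closes the ring without touching that centre.

Step 2
Reactants: 4 (4S)-4-methylcyclohex-2-en-1-one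
Product: 6 (4S)-3,4-dimethylcyclohex-2-en-1-one, via silyl enol ether 5 (not isolated)
Conditions: MeMgBr, CuI (10 mol%), Me3SiCl, THF, −78 °C; then Pd(OAc)2 (10 mol%), O2, DMSO, rt
Reagents that add atoms: methylmagnesium bromide, C[Mg]Br; chlorotrimethylsilane, C[Si](C)(C)Cl (silicon stays only in 5)
Why: Copper-catalysed conjugate addition places the methyl group at C3 anti to the C4 methyl and the enolate is trapped as its silyl enol ether, which Saegusa–Ito dehydrogenation converts back into the C2–C3 enone while the C4 centre stays untouched.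

Step 3
Reactants: 6 (4S)-3,4-dimethylcyclohex-2-en-1-one; 7 ethyl iodoacetate
Product: 9 ethyl 2-[(1R,3S)-2,2,3-trimethyl-6-oxocyclohexyl]acetate, via lithium enolate 8 (not isolated)
Conditions: Me2CuLi, Et2O, 0 °C; then 7, HMPA, THF, −40 to 0 °C
Reagents that add atoms: lithium dimethylcuprate, [Li+].C[Cu-]C (lithium stays only in 8)
Why: Gilman cuprate conjugate addition creates the gem-dimethyl carbon and gives the C1–C2 enolate regiospecifically, and its SN2 alkylation takes place by axial attack on the half-chair that keeps the C4 methyl equatorial (the other face would force a 1,3-diaxial clash), so the acetate arm ends trans to that methyl (1R).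

Step 4
Reactants: 9 ethyl 2-[(1R,3S)-2,2,3-trimethyl-6-oxocyclohexyl]acetate
Product: 10 ethyl 2-[(1S,3S)-2,2,3-trimethyl-6-methylidenecyclohexyl]acetate
Conditions: Zn, CH2Br2, TiCl4, THF, 0 °C to rt
Reagents that add atoms: dibromomethane, BrCBr
Why: Lombardo–Takai methylenation uses a non-basic CH2(ZnBr)2/TiCl4 reagent, so the hindered ketone becomes the exocyclic alkene without epimerising the adjacent α-centre and without attacking the ester.

Step 5
Reactants: 10 ethyl 2-[(1S,3S)-2,2,3-trimethyl-6-methylidenecyclohexyl]acetate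
Product: 11 2-[(1S,3S)-2,2,3-trimethyl-6-methylidenecyclohexyl]ethan-1-ol
Conditions: LiAlH4, Et2O, 0 °C
Reagents that add atoms: none
Why: Hydride reduction of the ester to the primary alcohol; no stereocentre is touched.

Step 6
Reactants: 11 2-[(1S,3S)-2,2,3-trimethyl-6-methylidenecyclohexyl]ethan-1-ol
Product: 12 (1S,3S)-1-(2-bromoethyl)-2,2,3-trimethyl-6-methylidenecyclohexane
Conditions: CBr4, PPh3, CH2Cl2, 0 °C
Reagents that add atoms: carbon tetrabromide, BrC(Br)(Br)Br
Why: Appel bromination of the primary alcohol (SN2 on the alkoxyphosphonium salt); no stereocentre is touched.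

Step 7
Reactants: 13 5-bromo-2-methylpent-2-ene
Product: 14 6-methylhept-5-en-1-yne
Conditions: LiC≡CH·H2NCH2CH2NH2, DMSO, 10 °C to rt
Reagents that add atoms: lithium acetylide–ethylenediamine complex, [Li]C#C.NCCN
Why: SN2 alkylation of lithium acetylide by the primary homoallylic bromide in DMSO.

Step 8
Reactants: 14 6-methylhept-5-en-1-yne
Product: 16 (1E)-1-iodo-2,6-dimethylhepta-1,5-diene, via alkenylalane 15 (not isolated)
Conditions: Me3Al, Cp2ZrCl2 (25 mol%), CH2Cl2, 0 °C to rt; then I2, THF, −30 °C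
Reagents that add atoms: trimethylaluminium, C[Al](C)C; iodine, II
Why: Negishi zirconium-catalysed methylalumination is a regioselective syn-carbometalation of the terminal alkyne (methyl to C2, aluminium to C1), and iodinolysis of the C–Al bond occurs with retention, which fixes the E trisubstituted alkene.

Step 9
Reactants: 16 (1E)-1-iodo-2,6-dimethylhepta-1,5-diene; 17 (4-bromobut-1-yn-1-yl)trimethylsilane
Product: 20 (5E)-6,10-dimethylundeca-5,9-dien-1-yne, via alkylzinc bromide 18 (not isolated), via silyl dienyne 19 (not isolated)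
Conditions: 17, Zn dust (I2 cat.), DMA, 70 °C; then 16, Pd(PPh3)4 (3 mol%), THF, rt; then K2CO3, MeOH, rt
Reagents that add atoms: zinc, [Zn] (zinc stays only in 18)
Why: Negishi sp3–sp2 cross-coupling of the homopropargylic zinc reagent with the alkenyl iodide proceeds with retention of the E geometry, and K2CO3/MeOH then removes the alkyne silyl group in the same flask.

Step 10
Reactants: 20 (5E)-6,10-dimethylundeca-5,9-dien-1-yne
Product: 23 (2E,6E)-3,7,11-trimethyldodeca-2,6,10-trien-1-ol (E,E-farnesol), via alkenylalane 21 (not isolated), via lithium aluminate 22 (not isolated)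
Conditions: Me3Al, Cp2ZrCl2 (25 mol%), CH2Cl2, rt; then n-BuLi, hexane, −78 °C; then (CH2O)n, THF, rt
Reagents that add atoms: trimethylaluminium, C[Al](C)C; n-butyllithium, [Li]CCCC (butyl and lithium stay only in 22); paraformaldehyde, C=O
Why: A second Negishi methylalumination (syn, regioselective) gives the E alkenylalane, whose butyl ate complex adds to formaldehyde with retention to give the 2E allylic alcohol.

Step 11
Reactants: 23 (2E,6E)-3,7,11-trimethyldodeca-2,6,10-trien-1-ol
Product: 24 diethyl (2E,6E)-3,7,11-trimethyldodeca-2,6,10-trien-1-yl phosphate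
Conditions: ClP(O)(OEt)2, pyridine, CH2Cl2, 0 °C
Reagents that add atoms: diethyl chlorophosphate, CCOP(=O)(Cl)OCC
Why: Phosphorylation of the primary allylic alcohol installs the leaving group needed for copper-catalysed SN2' substitution.

Step 12
Reactants: 25 but-3-yn-2-ol (racemic)
Product: 26 (but-3-yn-2-yloxy)(tert-butyl)dimethylsilane
Conditions: t-BuMe2SiCl, imidazole, DMF, rt
Reagents that add atoms: tert-butyldimethylsilyl chloride, CC(C)(C)[Si](C)(C)Cl
Why: Silyl protection of the secondary alcohol so that the alkyne can be hydroaluminated cleanly.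

Step 13
Reactants: 24 diethyl (2E,6E)-3,7,11-trimethyldodeca-2,6,10-trien-1-yl phosphate; 26 (but-3-yn-2-yloxy)(tert-butyl)dimethylsilane
Product: 28 tert-butyl{[(3E,5S,8E)-5-ethenyl-5,9,13-trimethyltetradeca-3,8,12-trien-2-yl]oxy}dimethylsilane, via alkenylalane 27 (not isolated)
Conditions: 26, i-Bu2AlH, hexane, 55 °C; then 24, CuCl2·2H2O (5 mol%), Ag2(NHC)2 (2.5 mol%; NHC = chiral sulfonate-bearing 4,5-diphenylimidazolin-2-ylidene, antipode giving 5S), THF, −15 °C
Reagents that add atoms: diisobutylaluminium hydride, CC(C)C[AlH]CC(C)C (aluminium stays only in 27)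
Why: syn-Hydroalumination gives the E alkenylalane, and NHC–copper-catalysed enantioselective allylic substitution delivers it SN2' to C3 of the E phosphate from the face chosen by the chiral carbene, which creates the vinyl-bearing quaternary centre as S and keeps the new alkene E.

Step 14
Reactants: 28 tert-butyl{[(3E,5S,8E)-5-ethenyl-5,9,13-trimethyltetradeca-3,8,12-trien-2-yl]oxy}dimethylsilane
Product: 29 (3E,5S,8E)-5-ethenyl-5,9,13-trimethyltetradeca-3,8,12-trien-2-ol
Conditions: Bu4NF, THF, 0 °C to rt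
Reagents that add atoms: none
Why: Fluoride cleavage of the silyl ether; the quaternary centre and the alkenes are untouched.

Step 15
Reactants: 29 (3E,5S,8E)-5-ethenyl-5,9,13-trimethyltetradeca-3,8,12-trien-2-ol
Product: 30 (3E,5S,8E)-2-chloro-5-ethenyl-5,9,13-trimethyltetradeca-3,8,12-triene
Conditions: PPh3, N-chlorosuccinimide, THF, −20 to 0 °C
Reagents that add atoms: N-chlorosuccinimide, O=C1CCC(=O)N1Cl
Why: Appel-type chlorination under neutral conditions gives the secondary allylic chloride; its configuration at C2 and any allylic transposition do not matter because both converge in the next step.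

Step 16
Reactants: 12 (1S,3S)-1-(2-bromoethyl)-2,2,3-trimethyl-6-methylidenecyclohexane; 30 (3E,5S,8E)-2-chloro-5-ethenyl-5,9,13-trimethyltetradeca-3,8,12-triene
Product: 32 (1S,3S)-1-[(3S,4E,6S,9E)-6-ethenyl-3,6,10,14-tetramethylpentadeca-4,9,13-trien-1-yl]-2,2,3-trimethyl-6-methylidenecyclohexane (CNP0322301.1), via alkylzinc bromide 31 (not isolated)
Conditions: 12, Zn dust (I2 cat.), DMA, 70 °C; then 30, NiCl2·CH3OCH2CH2OCH3 (5 mol%), 2,6-bis[(4R)-4-(2-phenylethyl)-4,5-dihydro-1,3-oxazol-2-yl]pyridine (5.5 mol%), NaCl, DMA/DMF 1:1, −10 °C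
Reagents that add atoms: zinc, [Zn] (zinc stays only in 31)
Why: Stereoconvergent nickel/Pybox-catalysed Negishi coupling: halogen abstraction by low-valent nickel turns both epimers of 30 into one planar allyl radical/allylnickel species, the alkyl group from 31 is joined at the methyl-bearing terminus (the other terminus is neopentylic, so the E alkene is kept), and the chiral ligand fixes the new centre as 3S by catalyst control.

**Compound list**

1 | propanal | CCC=O | starting material
2 | but-3-en-2-one (methyl vinyl ketone) | CC(=O)C=C | starting material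
3 | (2S)-2-methyl-5-oxohexanal | CC(=O)CC[C@H](C)C=O | intermediate
4 | (4S)-4-methylcyclohex-2-en-1-one | O=C1CC[C@H](C)C=C1 | intermediate
5 | trimethyl{[(3R,4S)-3,4-dimethylcyclohex-1-en-1-yl]oxy}silane | C[Si](C)(C)OC1=C[C@H](C)[C@@H](C)CC1 | intermediate
6 | (4S)-3,4-dimethylcyclohex-2-en-1-one | O=C1CC[C@H](C)C(C)=C1 | intermediate
7 | ethyl iodoacetate | CCOC(=O)CI | starting material
8 | lithium (4S)-3,3,4-trimethylcyclohex-1-en-1-olate | [Li+].[O-]C1=CC(C)(C)[C@@H](C)CC1 | intermediate
9 | ethyl 2-[(1R,3S)-2,2,3-trimethyl-6-oxocyclohexyl]acetate | CCOC(=O)C[C@H]1C(=O)CC[C@H](C)C1(C)C | intermediate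
10 | ethyl 2-[(1S,3S)-2,2,3-trimethyl-6-methylidenecyclohexyl]acetate | CCOC(=O)C[C@H]1C(=C)CC[C@H](C)C1(C)C | intermediate
11 | 2-[(1S,3S)-2,2,3-trimethyl-6-methylidenecyclohexyl]ethan-1-ol | OCC[C@H]1C(=C)CC[C@H](C)C1(C)C | intermediate
12 | (1S,3S)-1-(2-bromoethyl)-2,2,3-trimethyl-6-methylidenecyclohexane | BrCC[C@H]1C(=C)CC[C@H](C)C1(C)C | intermediate
13 | 5-bromo-2-methylpent-2-ene | CC(C)=CCCBr | starting material
14 | 6-methylhept-5-en-1-yne | C#CCCC=C(C)C | intermediate
15 | [(1E)-2,6-dimethylhepta-1,5-dien-1-yl]dimethylalumane | C[Al](C)/C=C(\C)CCC=C(C)C | intermediate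
16 | (1E)-1-iodo-2,6-dimethylhepta-1,5-diene | I/C=C(\C)CCC=C(C)C | intermediate
17 | (4-bromobut-1-yn-1-yl)trimethylsilane (C-silyl-protected 4-bromobut-1-yne) | C[Si](C)(C)C#CCCBr | starting material
18 | bromo[4-(trimethylsilyl)but-3-yn-1-yl]zinc | C[Si](C)(C)C#CCC[Zn]Br | intermediate
19 | trimethyl[(5E)-6,10-dimethylundeca-5,9-dien-1-yn-1-yl]silane | C[Si](C)(C)C#CCC/C=C(\C)CCC=C(C)C | intermediate
20 | (5E)-6,10-dimethylundeca-5,9-dien-1-yne | C#CCC/C=C(\C)CCC=C(C)C | intermediate
21 | dimethyl[(1E,5E)-2,6,10-trimethylundeca-1,5,9-trien-1-yl]alumane | C[Al](C)/C=C(\C)CC/C=C(\C)CCC=C(C)C | intermediate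
22 | lithium butyl(dimethyl)[(1E,5E)-2,6,10-trimethylundeca-1,5,9-trien-1-yl]aluminate | [Li+].CCCC[Al-](C)(C)/C=C(\C)CC/C=C(\C)CCC=C(C)C | intermediate
23 | (2E,6E)-3,7,11-trimethyldodeca-2,6,10-trien-1-ol | OC/C=C(\C)CC/C=C(\C)CCC=C(C)C | intermediate
24 | diethyl (2E,6E)-3,7,11-trimethyldodeca-2,6,10-trien-1-yl phosphate | CCOP(=O)(OCC)OC/C=C(\C)CC/C=C(\C)CCC=C(C)C | intermediate
25 | but-3-yn-2-ol (racemic) | CC(O)C#C | starting material
26 | (but-3-yn-2-yloxy)(tert-butyl)dimethylsilane (racemic) | CC(C#C)O[Si](C)(C)C(C)(C)C | intermediate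
27 | [(1E)-3-{[tert-butyl(dimethyl)silyl]oxy}but-1-en-1-yl]bis(2-methylpropyl)alumane | CC(C)C[Al](CC(C)C)/C=C/C(C)O[Si](C)(C)C(C)(C)C | intermediate
28 | tert-butyl{[(3E,5S,8E)-5-ethenyl-5,9,13-trimethyltetradeca-3,8,12-trien-2-yl]oxy}dimethylsilane (both C2 epimers) | C=C[C@@](C)(/C=C/C(C)O[Si](C)(C)C(C)(C)C)CC/C=C(\C)CCC=C(C)C | intermediate
29 | (3E,5S,8E)-5-ethenyl-5,9,13-trimethyltetradeca-3,8,12-trien-2-ol (both C2 epimers) | C=C[C@@](C)(/C=C/C(C)O)CC/C=C(\C)CCC=C(C)C | intermediate
30 | (3E,5S,8E)-2-chloro-5-ethenyl-5,9,13-trimethyltetradeca-3,8,12-triene (both C2 epimers) | C=C[C@@](C)(/C=C/C(C)Cl)CC/C=C(\C)CCC=C(C)C | intermediate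
31 | bromo{2-[(1S,3S)-2,2,3-trimethyl-6-methylidenecyclohexyl]ethyl}zinc | Br[Zn]CC[C@H]1C(=C)CC[C@H](C)C1(C)C | intermediate
32 | (1S,3S)-1-[(3S,4E,6S,9E)-6-ethenyl-3,6,10,14-tetramethylpentadeca-4,9,13-trien-1-yl]-2,2,3-trimethyl-6-methylidenecyclohexane (CNP0322301.1) | C=C[C@@](C)(/C=C/[C@@H](C)CC[C@H]1C(=C)CC[C@H](C)C1(C)C)CC/C=C(\C)CCC=C(C)C | target

**Step count and risks**

Total step count: 16 (ring fragment 6, chain fragment 9, final coupling 1).
Longest linear sequence: 9 steps (steps 7, 8, 9, 10, 11, 13, 14, 15, 16, starting from 13).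

Steps most likely to fail:

1. Step 16. The coupling must be regioselective and catalyst-controlled on a crowded, sensitive polyene chloride. The fallback sets out from 31 (together with 24) and comes back at 32. 3-Chlorobut-1-yne is hydroborated with pinacolborane (Cp2Zr(H)Cl cat.) to racemic (E)-2-(3-chlorobut-1-en-1-yl)-4,4,5,5-tetramethyl-1,3,2-dioxaborolane F1. The same nickel/Pybox coupling is then run between 31 and this small, unhindered chloride to give 4,4,5,5-tetramethyl-2-{(1E,3S)-3-methyl-5-[(1S,3S)-2,2,3-trimethyl-6-methylidenecyclohexyl]pent-1-en-1-yl}-1,3,2-dioxaborolane F2. Finally F2 is joined to phosphate 24 by NHC–copper-catalysed SN2' substitution (CuCl, NaOMe, chiral imidazolinium sulfonate, THF), which sets the quaternary centre and gives 32 directly.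

2. Step 3. Alkylation of the hindered cuprate-derived enolate may be slow, or may give O-alkylation or the cis isomer. The fallback sets out from 6 and comes back at 9. Me2CuLi with Me3SiCl gives trimethyl{[(4S)-3,3,4-trimethylcyclohex-1-en-1-yl]oxy}silane F3. F3 is then alkylated with 7 in a radical chain instead of an enolate SN2 (Et3B, air, CH2Cl2; or Ru(bpy)3Cl2 with blue light): the ethoxycarbonylmethyl radical adds axially to C2 and loss of Me3SiI gives 9.

3. Step 13. Enantio- and SN2' selectivity could be poor with the oxygenated alkenylalane. The fallback sets out from 23 and comes back at 29. Sharpless epoxidation (Ti(OiPr)4, D-(−)-diethyl tartrate, t-BuOOH) gives [(2R,3R)-3-[(3E)-4,8-dimethylnona-3,7-dien-1-yl]-3-methyloxiran-2-yl]methanol F4. The diethylaluminium acetylide made from 26 (n-BuLi, then Et2AlCl) opens the epoxide at C3 with inversion to (2S,3R,6E)-3-{3-[(tert-butyldimethylsilyl)oxy]but-1-yn-1-yl}-3,7,11-trimethyldodeca-6,10-diene-1,2-diol F5, which now carries the quaternary centre. I2/PPh3/imidazole converts the 1,2-diol into the vinyl group, giving tert-butyl{[(5S,8E)-5-ethenyl-5,9,13-trimethyltetradeca-8,12-dien-3-yn-2-yl]oxy}dimethylsilane F6. Bu4NF gives (5S,8E)-5-ethenyl-5,9,13-trimethyltetradeca-8,12-dien-3-yn-2-ol F7, and NaAlH2(OCH2CH2OCH3)2 reduces the propargylic alcohol trans to 29.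

**Further compounds**

F1 | step 16 | (E)-2-(3-chlorobut-1-en-1-yl)-4,4,5,5-tetramethyl-1,3,2-dioxaborolane (racemic) | CC(Cl)/C=C/B1OC(C)(C)C(C)(C)O1
F2 | step 16 | 4,4,5,5-tetramethyl-2-{(1E,3S)-3-methyl-5-[(1S,3S)-2,2,3-trimethyl-6-methylidenecyclohexyl]pent-1-en-1-yl}-1,3,2-dioxaborolane | CC1(C)OB(/C=C/[C@@H](C)CC[C@H]2C(=C)CC[C@H](C)C2(C)C)OC1(C)C
F3 | step 3 | trimethyl{[(4S)-3,3,4-trimethylcyclohex-1-en-1-yl]oxy}silane | C[Si](C)(C)OC1=CC(C)(C)[C@@H](C)CC1
F4 | step 13 | [(2R,3R)-3-[(3E)-4,8-dimethylnona-3,7-dien-1-yl]-3-methyloxiran-2-yl]methanol | OC[C@H]1O[C@]1(C)CC/C=C(\C)CCC=C(C)C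
F5 | step 13 | (2S,3R,6E)-3-{3-[(tert-butyldimethylsilyl)oxy]but-1-yn-1-yl}-3,7,11-trimethyldodeca-6,10-diene-1,2-diol | OC[C@@H](O)[C@@](C)(C#CC(C)O[Si](C)(C)C(C)(C)C)CC/C=C(\C)CCC=C(C)C
F6 | step 13 | tert-butyl{[(5S,8E)-5-ethenyl-5,9,13-trimethyltetradeca-8,12-dien-3-yn-2-yl]oxy}dimethylsilane | C=C[C@@](C)(C#CC(C)O[Si](C)(C)C(C)(C)C)CC/C=C(\C)CCC=C(C)C
F7 | step 13 | (5S,8E)-5-ethenyl-5,9,13-trimethyltetradeca-8,12-dien-3-yn-2-ol | C=C[C@@](C)(C#CC(C)O)CC/C=C(\C)CCC=C(C)C
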